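The constants were set for the occasion; the result is computed.

Going from the coldest flask to the hottest, the exit of the open intermediate to product sped up 474 times and its formation 47 times, so this note to the next person at the bench concerns what a cold flask holds and what it pays.

the same everywhere: starting material 0.30 M; partner 0.360 M; capture agent 0.0150 M; protic impurity 0.0300 M; time 20 h

| charge | remark | temperature |
|---|---|---|
| Tuesday's | at 95 °C until 4.0 h, from then on at 45 °C |  |
| Thursday's |  | 95 °C |
| Saturday's |  | 45 °C |
| Friday's |  | 70 °C |

    open intermediate + capture agent → trapped intermediate (k1 = 0.948 /M/h, Ea1 = 61.0 kJ/mol)
    starting material + product ⇌ idle adduct, settled at all times (K2 = 3.8 /M, ΔH2 = −52.0 kJ/mol)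
    starting material + protic impurity → quenched substrate (k3 = 0.403 /M/h, Ea3 = 89.0 kJ/mol)
    starting material + partner ⇌ open intermediate (K4 = 0.565 /M, k4 = 1.15 /M/h, Ea4 = 75.0 kJ/mol, ΔH4 = −68.0 kJ/mol)
    open intermediate → product (k5 = 0.0173 /h, Ea5 = 120 kJ/mol)
    (constants at 70 °C)

1. the flask that comes out highest in amount of product, in percent of the starting material charged, or "all alike" when all lie within 1.5 percentage points (Tuesday's / Thursday's / Saturday's / Friday's / all alike)
2. product at the end, in percent of the starting material charged, Tuesday's
3. product at the end, in percent of the starting material charged, Thursday's
4. product at the end, in percent of the starting material charged, Saturday's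
5. product at the end, in percent of the starting material charged, Friday's

- a species is counted by the starting material in it: one idle adduct counts as two
- amounts and yields of product count idle adduct too
- constants are those at 70 °C; use the activation energies and enthalpies for any other temperature
- in an amount of product, one idle adduct counts as one product

1. I started from the rule for Tuesday's flask after the change to 45 °C. Product forms at first order from the open intermediate, so with c(open intermediate) steady over a stretch Δt, the rate integrates in closed form to a gain in c(product) of k·c(open intermediate)·Δt.

2. I scaled the exit constant to 45 °C and got 6.35 × 10⁻⁴ /h. I called this the cold leak, the first-order rate constant of the exit in the cold. Over the 16.0 h of Tuesday's cold stretch, it passes on 1.02 % of whatever stands open and stays steady.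

3. At 95 °C I took the opening step as balanced, because its reverse constant, 61.2 /h, was far larger than the exit constant, 0.301 /h. At the starting c(partner), Tuesday's hot 4.0 h then make 4.85 % of the charge, and somewhat less as the reagents fall.

4. Even with the whole charge open, the leak adds 1.02 % of it, so I expected Tuesday's flask to end below 5.87 %.

5. The same starting rates over 20 h give 24.3 % for Thursday's flask and 7.04 % for Friday's. The leak on the whole charge gives 1.27 % for Saturday's. I therefore put Thursday's highest.

6. Do not count as product the open intermediate that fills Tuesday's flask in the cold: over the cold stretch the leak passes on 1.02 % of it.

The forecast, which “treated the open intermediate as pre-equilibrated”, named Thursday's and gave 4.2 % for Tuesday's, 16.5 % for Thursday's, 0.33 % for Saturday's and 4.4 % for Friday's.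

The flasks ended at 4.17 % for Tuesday's, 16.4 % for Thursday's, 0.331 % for Saturday's and 4.49 % for Friday's, which put Thursday's highest. Tuesday's flask held 30.3 % of its charge as open intermediate at 20.0 h, and the leak on that is 0.309 % of the charge. Left until 2.0 d, Tuesday's flask held 35.5 % open. The cold leak on the mean of those two readings, over the further 28.0 h, gives 0.584 % of the charge, and that flask read 4.78 %, which is 0.61 percentage points above Tuesday's.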